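**Retrosynthetic overview**
- Last operation: a fluoride-triggered cascade closes the dihydrobenzofuran (p-quinone methide released from a cyclic carbonate) and the γ-lactone together, removes every protecting group and sets both trans relationships.
- The acyclic precursor comes from an oxidative enolate heterocoupling (the C8–C8' bond) of an Evans imide (ring C/D arm) with a tert-butyl ester (ring A/B arm), followed by imide reduction.
- Both arms are aryl bromides extended by Heck/hydrogenation; both β-5 units come from one arylacetyl oxazolidinone, by a boron syn-aldol (future closed unit) or a MgCl2 anti-aldol (open diol) with silylated vanillin.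
- The arylacetyl imide comes from 4-bromo-2-methoxyphenol and ethyl glyoxylate (ortho-hydroxyalkylation, deoxygenation, silylation, acylation).
- Ring order: all four benzene rings are bought; dihydrobenzofuran and lactone are formed last, simultaneously.

Assumption and shorthand: the target is made exactly as written in the SMILES (lactone 3R,4R; dihydrobenzofuran 2S,3R; open diol 1S,2S); TBS = tert-butyldimethylsilyl, TBSO = its ether, G = 3-methoxy-4-(TBSO)phenyl; ring A = guaiacyl ring on the dihydrobenzofuran, ring B = its benzo ring, ring C = central ring carrying the open diol, ring D = guaiacyl ring of the open diol.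

**Step 1**
Reactants: 1 4-bromo-2-methoxyphenol; 2 ethyl glyoxylate
Product: 3 ethyl 2-(5-bromo-2-hydroxy-3-methoxyphenyl)-2-hydroxyacetate (racemic)
Conditions: TiCl4 (1.0 equiv), CH2Cl2, −30 → 0 °C; aqueous work-up
Reagents that add atoms: none
Why: Casiraghi-type ortho-hydroxyalkylation (Friedel–Crafts) in which the aryloxytitanium species delivers the glyoxylate to the only free ortho position (para is blocked by Br); the new carbinol centre is racemic and is removed in step 2.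

**Step 2**
Reactants: 3 ethyl 2-(5-bromo-2-hydroxy-3-methoxyphenyl)-2-hydroxyacetate
Product: 4 2-(5-bromo-2-hydroxy-3-methoxyphenyl)acetic acid
Conditions: H3PO2 (50% aq., 3 equiv), I2 (0.2 equiv), AcOH, 90 °C
Reagents that add atoms: water, O
Why: Hypophosphorous acid–iodine deoxygenation of a mandelate (HI made in the flask converts the benzylic alcohol to the iodide and reduces it) while the hot aqueous acid hydrolyses the ethyl ester; aryl bromide and methyl ether are inert.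

**Step 3**
Reactants: 4 2-(5-bromo-2-hydroxy-3-methoxyphenyl)acetic acid
Product: 6 2-[5-bromo-3-methoxy-2-(TBSO)phenyl]acetic acid, via silyl ester 5 (not isolated)
Conditions: TBSCl (2.5 equiv), imidazole, DMF, 23 °C; then AcOH/THF/H2O, 23 °C
Reagents that add atoms: tert-butyldimethylsilyl chloride, CC(C)(C)[Si](C)(C)Cl
Why: Exhaustive silylation followed by selective hydrolysis of the far more labile silyl ester leaves the hindered aryl silyl ether (protecting-group chemistry).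

**Step 4**
Reactants: 6 2-[5-bromo-3-methoxy-2-(TBSO)phenyl]acetic acid; 7 (S)-4-benzyloxazolidin-2-one
Product: 9 (S)-4-benzyl-3-{2-[5-bromo-3-methoxy-2-(TBSO)phenyl]acetyl}oxazolidin-2-one, via mixed anhydride 8 (not isolated)
Conditions: t-BuCOCl, Et3N, THF, −20 °C; then 7, LiCl, −20 → 23 °C
Reagents that add atoms: none
Why: Mixed pivalic anhydride activation and LiCl-assisted N-acylation of the oxazolidinone (standard attachment of an Evans auxiliary), with attack at the less hindered arylacetyl carbonyl.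

**Step 5**
Reactants: 9 (S)-4-benzyl-3-{2-[5-bromo-3-methoxy-2-(TBSO)phenyl]acetyl}oxazolidin-2-one; 10 3-methoxy-4-(TBSO)benzaldehyde
Product: 11 (S)-4-benzyl-3-{(2S,3S)-2-[5-bromo-3-methoxy-2-(TBSO)phenyl]-3-hydroxy-3-G-propanoyl}oxazolidin-2-one
Conditions: Bu2BOTf, i-Pr2NEt, CH2Cl2, −78 → 0 °C; then pH 7 buffer, MeOH, H2O2, 0 °C
Reagents that add atoms: none
Why: Evans boron syn-aldol in which the Z-boron enolate reacts through a Zimmerman–Traxler chair on the face away from the benzyl group, setting the acyl chain as (2S,3S), so that C2 becomes the R-configured C3 of the later dihydrobenzofuran.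

**Step 6**
Reactants: 11 syn aldol adduct
Product: 12 (1S,2R)-2-[5-bromo-3-methoxy-2-(TBSO)phenyl]-1-G-propane-1,3-diol
Conditions: LiBH4, MeOH (1 equiv), THF, 0 °C
Reagents that add atoms: none
Why: Reductive cleavage of the N-acyl oxazolidinone (hydride attack at the exocyclic carbonyl) gives the primary alcohol without touching either stereocentre or the aryl bromide.

**Step 7**
Reactants: 12 (1S,2R)-diol; 13 tert-butyl acrylate
Product: 15 tert-butyl 3-{3-[(1S,2R)-1,3-dihydroxy-1-G-propan-2-yl]-5-methoxy-4-(TBSO)phenyl}propanoate, via cinnamate 14 (not isolated)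
Conditions: Pd(OAc)2 (5 mol%), P(t-Bu)3·HBF4, Cy2NMe, dioxane, 80 °C; then Pd/C (10 wt%), H2 (1 atm), 23 °C, same flask
Reagents that add atoms: none
Why: Mizoroki–Heck coupling of the aryl bromide with the acrylate followed by Pd/C hydrogenation of the cinnamate installs the propanoate arm, the amine present suppressing benzylic C–O hydrogenolysis.

**Step 8**
Reactants: 15 tert-butyl 3-{3-[(1S,2R)-1,3-dihydroxy-1-G-propan-2-yl]-5-methoxy-4-(TBSO)phenyl}propanoate
Product: 16 tert-butyl 3-{3-methoxy-5-[(4S,5R)-4-G-2-oxo-1,3-dioxan-5-yl]-4-(TBSO)phenyl}propanoate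
Conditions: CDI (1.5 equiv), DMAP (10 mol%), CH2Cl2, 23 → 40 °C
Reagents that add atoms: 1,1'-carbonyldiimidazole, O=C(n1ccnc1)n1ccnc1
Why: Carbonylation of the 1,3-diol gives the six-membered cyclic carbonate, which masks both hydroxyls in one step and turns the benzylic C–O bond into the leaving group needed in step 16.

**Step 9**
Reactants: 9 (S)-4-benzyl-3-{2-[5-bromo-3-methoxy-2-(TBSO)phenyl]acetyl}oxazolidin-2-one; 10 3-methoxy-4-(TBSO)benzaldehyde
Product: 18 (S)-4-benzyl-3-{(2R,3S)-2-[5-bromo-3-methoxy-2-(TBSO)phenyl]-3-hydroxy-3-G-propanoyl}oxazolidin-2-one, via trimethylsilyl ether 17 (not isolated)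
Conditions: MgCl2 (20 mol%), Et3N, Me3SiCl, EtOAc, 23 °C; then CF3CO2H (cat.), MeOH, 0 °C
Reagents that add atoms: none
Why: Evans MgCl2-catalysed direct anti-aldol in which the chelated magnesium Z-enolate reacts on the face opposite to the benzyl group through a boat transition state and is trapped as the silyl ether, giving the (2R,3S) anti adduct that corresponds to the (1S,2S) diol of the target.

**Step 10**
Reactants: 18 anti aldol adduct
Product: 19 (1S,2S)-2-[5-bromo-3-methoxy-2-(TBSO)phenyl]-1-G-propane-1,3-diol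
Conditions: LiBH4, MeOH (1 equiv), THF, 0 °C
Reagents that add atoms: none
Why: Reductive cleavage of the N-acyl oxazolidinone by LiBH4, as in step 6, leaves both stereocentres untouched.

**Step 11**
Reactants: 19 (1S,2S)-diol
Product: 20 (1S,2S)-2-[5-bromo-3-methoxy-2-(TBSO)phenyl]-1-G-1,3-bis(TBSO)propane
Conditions: TBSOTf (2.5 equiv), 2,6-lutidine, CH2Cl2, −78 → 0 °C
Reagents that add atoms: tert-butyldimethylsilyl triflate, CC(C)(C)[Si](C)(C)OS(=O)(=O)C(F)(F)F
Why: Silyl triflate silylation of both hydroxyls (the hindered benzylic one needs the triflate) protects them from the strong base of step 14.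

**Step 12**
Reactants: 7 (S)-4-benzyloxazolidin-2-one; 21 acryloyl chloride
Product: 22 (S)-3-acryloyl-4-benzyloxazolidin-2-one
Conditions: n-BuLi, THF, −78 °C; then 21, −78 → 0 °C
Reagents that add atoms: none
Why: N-Acylation of the lithiated oxazolidinone (Evans acylation) gives the Heck acceptor that already carries the auxiliary needed in step 14.

**Step 13**
Reactants: 20 bis-silyl ether aryl bromide; 22 (S)-3-acryloyl-4-benzyloxazolidin-2-one
Product: 24 (S)-4-benzyl-3-[3-{3-[(1S,2S)-1-G-1,3-bis(TBSO)propan-2-yl]-5-methoxy-4-(TBSO)phenyl}propanoyl]oxazolidin-2-one, via cinnamoyl imide 23 (not isolated)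
Conditions: Pd(OAc)2 (5 mol%), P(t-Bu)3·HBF4, Cy2NMe, dioxane, 80 °C; then Pd/C (10 wt%), H2 (1 atm), 23 °C, same flask
Reagents that add atoms: none
Why: Mizoroki–Heck coupling with the acrylimide and Pd/C hydrogenation give the 3-arylpropanoyl imide, silyl ethers and imide being stable to both.

**Step 14**
Reactants: 24 ring C/D propanoyl imide; 16 ring A/B tert-butyl ester (1.5 equiv)
Product: 25 tert-butyl (2RS,3R)-4-[(S)-4-benzyl-2-oxooxazolidin-3-yl]-3-{3-[(1S,2S)-1-G-1,3-bis(TBSO)propan-2-yl]-5-methoxy-4-(TBSO)benzyl}-2-{3-methoxy-5-[(4S,5R)-4-G-2-oxo-1,3-dioxan-5-yl]-4-(TBSO)benzyl}-4-oxobutanoate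
Conditions: LiN(i-Pr)2 (2.1 equiv), THF, −78 °C; then Fe(acac)3 (2.2 equiv), −78 → 23 °C
Reagents that add atoms: none
Why: Baran-type oxidative enolate heterocoupling in which the two lithium enolates are oxidised by Fe(acac)3 (trivalent iron goes to divalent iron) and the C–C bond forms on the imide enolate face opposite to the benzyl group, setting the imide α-carbon (later lactone C4) as R, while the ester α-carbon forms as a mixture that is equilibrated in step 16.

**Step 15**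
Reactants: 25 heterocoupling product
Product: 26 tert-butyl (2RS,3R)-3-{3-[(1S,2S)-1-G-1,3-bis(TBSO)propan-2-yl]-5-methoxy-4-(TBSO)benzyl}-4-hydroxy-2-{3-methoxy-5-[(4S,5R)-4-G-2-oxo-1,3-dioxan-5-yl]-4-(TBSO)benzyl}butanoate
Conditions: LiBH4 (1.2 equiv), MeOH (1 equiv), THF, −10 → 0 °C
Reagents that add atoms: none
Why: Chemoselective reductive removal of the auxiliary, LiBH4 reducing the activated imide carbonyl far faster than the tert-butyl ester or the cyclic carbonate, and the tert-butyl ester being too hindered to lactonise under these conditions.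

**Step 16**
Reactants: 26 γ-hydroxy tert-butyl ester
Product: 28 (3R,4R)-4-{3-[(1S,2S)-1,3-dihydroxy-1-(4-hydroxy-3-methoxyphenyl)propan-2-yl]-4-hydroxy-5-methoxybenzyl}-3-{[(2S,3R)-2-(4-hydroxy-3-methoxyphenyl)-3-(hydroxymethyl)-7-methoxy-2,3-dihydrobenzofuran-5-yl]methyl}dihydrofuran-2(3H)-one, via quinone methide 27 (not isolated)
Conditions: TBAF (1.0 M in THF, dried over 4 Å sieves, 12 equiv), THF, 0 → 23 °C, 12 h; AcOH quench
Reagents that add atoms: none
Why: Proposed new method: fluoride removes the six silyl groups, the ring A phenoxide expels the cyclic carbonate (1,6-elimination, then loss of CO2) to give the p-quinone methide, the ring B phenoxide adds to it 5-exo (oxa-Michael) to close the trans-dihydrobenzofuran with C2 set as S under control of C3 as in biomimetic β-5 phenylcoumaran closure, and the primary alkoxide lactonises onto the tert-butyl ester while the basic phenoxide/fluoride medium epimerises the lactone α-carbon to the more stable trans (3R) isomer; the closest known reactions are fluoride-triggered quinone methide cyclisations and base-mediated lactonisation–epimerisation of γ-hydroxy esters to trans-dibenzylbutyrolactones.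

**Compound list**

1 | 4-bromo-2-methoxyphenol | COc1cc(Br)ccc1O | starting material
2 | ethyl glyoxylate | CCOC(=O)C=O | starting material
3 | ethyl 2-(5-bromo-2-hydroxy-3-methoxyphenyl)-2-hydroxyacetate (racemic) | CCOC(=O)C(O)c1cc(Br)cc(OC)c1O | intermediate
4 | 2-(5-bromo-2-hydroxy-3-methoxyphenyl)acetic acid | OC(=O)Cc1cc(Br)cc(OC)c1O | intermediate
5 | TBS 2-[5-bromo-3-methoxy-2-(TBSO)phenyl]acetate (silyl ester, not isolated) | COc1cc(Br)cc(CC(=O)O[Si](C)(C)C(C)(C)C)c1O[Si](C)(C)C(C)(C)C | intermediate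
6 | 2-[5-bromo-3-methoxy-2-(TBSO)phenyl]acetic acid | COc1cc(Br)cc(CC(=O)O)c1O[Si](C)(C)C(C)(C)C | intermediate
7 | (S)-4-benzyloxazolidin-2-one | O=C1N[C@@H](Cc2ccccc2)CO1 | starting material
8 | 2-[5-bromo-3-methoxy-2-(TBSO)phenyl]acetic pivalic anhydride (mixed anhydride, not isolated) | COc1cc(Br)cc(CC(=O)OC(=O)C(C)(C)C)c1O[Si](C)(C)C(C)(C)C | intermediate
9 | (S)-4-benzyl-3-{2-[5-bromo-3-methoxy-2-(TBSO)phenyl]acetyl}oxazolidin-2-one | COc1cc(Br)cc(CC(=O)N2[C@@H](Cc3ccccc3)COC2=O)c1O[Si](C)(C)C(C)(C)C | intermediate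
10 | 3-methoxy-4-(TBSO)benzaldehyde | COc1cc(C=O)ccc1O[Si](C)(C)C(C)(C)C | starting material
11 | (S)-4-benzyl-3-{(2S,3S)-2-[5-bromo-3-methoxy-2-(TBSO)phenyl]-3-hydroxy-3-G-propanoyl}oxazolidin-2-one (syn aldol adduct) | COc1cc(ccc1O[Si](C)(C)C(C)(C)C)[C@@H](O)[C@@H](C(=O)N2[C@@H](Cc3ccccc3)COC2=O)c4cc(Br)cc(OC)c4O[Si](C)(C)C(C)(C)C | intermediate
12 | (1S,2R)-2-[5-bromo-3-methoxy-2-(TBSO)phenyl]-1-G-propane-1,3-diol | COc1cc(ccc1O[Si](C)(C)C(C)(C)C)[C@@H](O)[C@@H](CO)c2cc(Br)cc(OC)c2O[Si](C)(C)C(C)(C)C | intermediate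
13 | tert-butyl acrylate | C=CC(=O)OC(C)(C)C | starting material
14 | tert-butyl (E)-3-{3-[(1S,2R)-1,3-dihydroxy-1-G-propan-2-yl]-5-methoxy-4-(TBSO)phenyl}acrylate (cinnamate, not isolated) | COc1cc(ccc1O[Si](C)(C)C(C)(C)C)[C@@H](O)[C@@H](CO)c2cc(/C=C/C(=O)OC(C)(C)C)cc(OC)c2O[Si](C)(C)C(C)(C)C | intermediate
15 | tert-butyl 3-{3-[(1S,2R)-1,3-dihydroxy-1-G-propan-2-yl]-5-methoxy-4-(TBSO)phenyl}propanoate | COc1cc(ccc1O[Si](C)(C)C(C)(C)C)[C@@H](O)[C@@H](CO)c2cc(CCC(=O)OC(C)(C)C)cc(OC)c2O[Si](C)(C)C(C)(C)C | intermediate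
16 | tert-butyl 3-{3-methoxy-5-[(4S,5R)-4-G-2-oxo-1,3-dioxan-5-yl]-4-(TBSO)phenyl}propanoate | COc1cc(ccc1O[Si](C)(C)C(C)(C)C)[C@H]2OC(=O)OC[C@H]2c3cc(CCC(=O)OC(C)(C)C)cc(OC)c3O[Si](C)(C)C(C)(C)C | intermediate
17 | (S)-4-benzyl-3-{(2R,3S)-2-[5-bromo-3-methoxy-2-(TBSO)phenyl]-3-G-3-(trimethylsilyloxy)propanoyl}oxazolidin-2-one (not isolated) | COc1cc(ccc1O[Si](C)(C)C(C)(C)C)[C@@H](O[Si](C)(C)C)[C@H](C(=O)N2[C@@H](Cc3ccccc3)COC2=O)c4cc(Br)cc(OC)c4O[Si](C)(C)C(C)(C)C | intermediate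
18 | (S)-4-benzyl-3-{(2R,3S)-2-[5-bromo-3-methoxy-2-(TBSO)phenyl]-3-hydroxy-3-G-propanoyl}oxazolidin-2-one (anti aldol adduct) | COc1cc(ccc1O[Si](C)(C)C(C)(C)C)[C@@H](O)[C@H](C(=O)N2[C@@H](Cc3ccccc3)COC2=O)c4cc(Br)cc(OC)c4O[Si](C)(C)C(C)(C)C | intermediate
19 | (1S,2S)-2-[5-bromo-3-methoxy-2-(TBSO)phenyl]-1-G-propane-1,3-diol | COc1cc(ccc1O[Si](C)(C)C(C)(C)C)[C@@H](O)[C@H](CO)c2cc(Br)cc(OC)c2O[Si](C)(C)C(C)(C)C | intermediate
20 | (1S,2S)-2-[5-bromo-3-methoxy-2-(TBSO)phenyl]-1-G-1,3-bis(TBSO)propane | COc1cc(ccc1O[Si](C)(C)C(C)(C)C)[C@@H](O[Si](C)(C)C(C)(C)C)[C@H](CO[Si](C)(C)C(C)(C)C)c2cc(Br)cc(OC)c2O[Si](C)(C)C(C)(C)C | intermediate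
21 | acryloyl chloride | C=CC(=O)Cl | starting material
22 | (S)-3-acryloyl-4-benzyloxazolidin-2-one | C=CC(=O)N1[C@@H](Cc2ccccc2)COC1=O | intermediate
23 | (S)-4-benzyl-3-[(E)-3-{3-[(1S,2S)-1-G-1,3-bis(TBSO)propan-2-yl]-5-methoxy-4-(TBSO)phenyl}acryloyl]oxazolidin-2-one (cinnamoyl imide, not isolated) | COc1cc(ccc1O[Si](C)(C)C(C)(C)C)[C@@H](O[Si](C)(C)C(C)(C)C)[C@H](CO[Si](C)(C)C(C)(C)C)c2cc(/C=C/C(=O)N3[C@@H](Cc4ccccc4)COC3=O)cc(OC)c2O[Si](C)(C)C(C)(C)C | intermediate
24 | (S)-4-benzyl-3-[3-{3-[(1S,2S)-1-G-1,3-bis(TBSO)propan-2-yl]-5-methoxy-4-(TBSO)phenyl}propanoyl]oxazolidin-2-one | COc1cc(ccc1O[Si](C)(C)C(C)(C)C)[C@@H](O[Si](C)(C)C(C)(C)C)[C@H](CO[Si](C)(C)C(C)(C)C)c2cc(CCC(=O)N3[C@@H](Cc4ccccc4)COC3=O)cc(OC)c2O[Si](C)(C)C(C)(C)C | intermediate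
25 | tert-butyl (2RS,3R)-4-[(S)-4-benzyl-2-oxooxazolidin-3-yl]-3-{3-[(1S,2S)-1-G-1,3-bis(TBSO)propan-2-yl]-5-methoxy-4-(TBSO)benzyl}-2-{3-methoxy-5-[(4S,5R)-4-G-2-oxo-1,3-dioxan-5-yl]-4-(TBSO)benzyl}-4-oxobutanoate (C2 epimer mixture) | COc1cc([C@@H](O[Si](C)(C)C(C)(C)C)[C@H](CO[Si](C)(C)C(C)(C)C)c2cc(C[C@@H](C(=O)N5[C@@H](Cc6ccccc6)COC5=O)C(Cc3cc(OC)c(O[Si](C)(C)C(C)(C)C)c(c3)[C@@H]4COC(=O)O[C@@H]4c7ccc(O[Si](C)(C)C(C)(C)C)c(OC)c7)C(=O)OC(C)(C)C)cc(OC)c2O[Si](C)(C)C(C)(C)C)ccc1O[Si](C)(C)C(C)(C)C | intermediate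
26 | tert-butyl (2RS,3R)-3-{3-[(1S,2S)-1-G-1,3-bis(TBSO)propan-2-yl]-5-methoxy-4-(TBSO)benzyl}-4-hydroxy-2-{3-methoxy-5-[(4S,5R)-4-G-2-oxo-1,3-dioxan-5-yl]-4-(TBSO)benzyl}butanoate (C2 epimer mixture) | COc1cc([C@@H](O[Si](C)(C)C(C)(C)C)[C@H](CO[Si](C)(C)C(C)(C)C)c2cc(C[C@@H](CO)C(Cc3cc(OC)c(O[Si](C)(C)C(C)(C)C)c(c3)[C@@H]4COC(=O)O[C@@H]4c7ccc(O[Si](C)(C)C(C)(C)C)c(OC)c7)C(=O)OC(C)(C)C)cc(OC)c2O[Si](C)(C)C(C)(C)C)ccc1O[Si](C)(C)C(C)(C)C | intermediate
27 | quinone methide: tert-butyl (2RS,3R)-3-{3-[(1S,2S)-1-(4-hydroxy-3-methoxyphenyl)-1,3-bis(TBSO)propan-2-yl]-4-hydroxy-5-methoxybenzyl}-4-hydroxy-2-{4-hydroxy-3-[(2R)-1-hydroxy-3-(3-methoxy-4-oxocyclohexa-2,5-dien-1-ylidene)propan-2-yl]-5-methoxybenzyl}butanoate (drawn with the two alkyl silyl ethers still in place; not isolated) | COc1cc([C@@H](O[Si](C)(C)C(C)(C)C)[C@H](CO[Si](C)(C)C(C)(C)C)c2cc(C[C@@H](CO)C(Cc3cc(OC)c(O)c(c3)[C@H](CO)C=C4C=CC(=O)C(OC)=C4)C(=O)OC(C)(C)C)cc(OC)c2O)ccc1O | intermediate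
28 | (3R,4R)-4-{3-[(1S,2S)-1,3-dihydroxy-1-(4-hydroxy-3-methoxyphenyl)propan-2-yl]-4-hydroxy-5-methoxybenzyl}-3-{[(2S,3R)-2-(4-hydroxy-3-methoxyphenyl)-3-(hydroxymethyl)-7-methoxy-2,3-dihydrobenzofuran-5-yl]methyl}dihydrofuran-2(3H)-one | COc1cc([C@@H](O)[C@H](CO)c2cc(C[C@H]3COC(=O)[C@@H]3Cc3cc(OC)c4c(c3)[C@H](CO)[C@@H](c3ccc(O)c(OC)c3)O4)cc(OC)c2O)ccc1O | target

**Totals**

Total step count: 16. Longest linear sequence: 11 steps (steps 1–4, then 5–8 or 9–11 and 13, then 14–16).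

**Three steps most likely to fail**

Step 16 (the double ring closure) is the riskiest. The quinone methide can be trapped by residual water before the ring B phenoxide is free. Lactonisation of the tert-butyl ester or equilibration of the lactone α-carbon may be incomplete at 23 °C. The free phenolic product is base-sensitive. The fallback sets out from 26 and separates the two ring closures: DBU in toluene at 60 °C, without fluoride, lactonises the γ-hydroxy ester and equilibrates the α-carbon to give the silylated trans-lactone carbonate F1, which can be purified from any cis isomer. A short treatment with TBAF in THF at −20 °C, quenched with AcOH, then only has to trigger the quinone methide closure and desilylation. This comes back to the route at 28.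

Step 14 (oxidative heterocoupling) is the second risk. Homodimers, a modest yield on such large partners, incomplete facial control at the imide carbon and attack on the cyclic carbonate are all possible. The fallback sets out from 16: its lithium enolate (LiN(SiMe3)2, THF, −78 °C) is iodinated with I2 to the α-iodo ester F2. The sodium enolate of 24 (NaN(SiMe3)2, THF, −78 → −20 °C) is then alkylated by F2 on the face opposite to the benzyl group, a two-electron Evans alkylation in place of the oxidative coupling. This comes back to the route at 25.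

Step 9 (MgCl2 anti-aldol) is the third risk, because an arylacetyl imide is more acidic and more retro-aldol-prone than the usual propionyl substrates, so the anti selectivity is not assured. The fallback sets out from 6 and switches the stereocontrol element to a sulfur auxiliary of opposite configuration reacting through a non-chelated enolate. Acid 6 is coupled with (R)-4-benzylthiazolidine-2-thione (DCC, DMAP, CH2Cl2) to the N-acyl thiazolidinethione F3. The MgBr2·OEt2-catalysed aldol with 10 (Et3N, Me3SiCl, EtOAc) gives the silyl ether F4, and acidic methanol gives the anti adduct F5, which has the same (2R,3S) acyl chain as 18. LiBH4 then cleaves the auxiliary, and the sequence comes back to the route at 19.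

**Further compounds**

F1 | step 16 | (3R,4R)-4-{3-[(1S,2S)-1-G-1,3-bis(TBSO)propan-2-yl]-5-methoxy-4-(TBSO)benzyl}-3-{3-methoxy-5-[(4S,5R)-4-G-2-oxo-1,3-dioxan-5-yl]-4-(TBSO)benzyl}dihydrofuran-2(3H)-one | COc1cc([C@@H](O[Si](C)(C)C(C)(C)C)[C@H](CO[Si](C)(C)C(C)(C)C)c2cc(C[C@H]3COC(=O)[C@@H]3Cc3cc(OC)c(O[Si](C)(C)C(C)(C)C)c(c3)[C@@H]4COC(=O)O[C@@H]4c7ccc(O[Si](C)(C)C(C)(C)C)c(OC)c7)cc(OC)c2O[Si](C)(C)C(C)(C)C)ccc1O[Si](C)(C)C(C)(C)C
F2 | step 14 | tert-butyl (2RS)-2-iodo-3-{3-methoxy-5-[(4S,5R)-4-G-2-oxo-1,3-dioxan-5-yl]-4-(TBSO)phenyl}propanoate | COc1cc(ccc1O[Si](C)(C)C(C)(C)C)[C@H]2OC(=O)OC[C@H]2c3cc(CC(I)C(=O)OC(C)(C)C)cc(OC)c3O[Si](C)(C)C(C)(C)C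
F3 | step 9 | (R)-4-benzyl-3-{2-[5-bromo-3-methoxy-2-(TBSO)phenyl]acetyl}thiazolidine-2-thione | COc1cc(Br)cc(CC(=O)N2[C@H](Cc3ccccc3)CSC2=S)c1O[Si](C)(C)C(C)(C)C
F4 | step 9 | (R)-4-benzyl-3-{(2R,3S)-2-[5-bromo-3-methoxy-2-(TBSO)phenyl]-3-G-3-(trimethylsilyloxy)propanoyl}thiazolidine-2-thione | COc1cc(ccc1O[Si](C)(C)C(C)(C)C)[C@@H](O[Si](C)(C)C)[C@H](C(=O)N2[C@H](Cc3ccccc3)CSC2=S)c4cc(Br)cc(OC)c4O[Si](C)(C)C(C)(C)C
F5 | step 9 | (R)-4-benzyl-3-{(2R,3S)-2-[5-bromo-3-methoxy-2-(TBSO)phenyl]-3-hydroxy-3-G-propanoyl}thiazolidine-2-thione | COc1cc(ccc1O[Si](C)(C)C(C)(C)C)[C@@H](O)[C@H](C(=O)N2[C@H](Cc3ccccc3)CSC2=S)c4cc(Br)cc(OC)c4O[Si](C)(C)C(C)(C)C
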